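**Retrosynthetic overview**

- Numbering (hirsutinolide): C1 hemiketal carbon, C4 ether carbon (CH3-15), C5=C6 enol-lactone olefin, C7=C11 butenolide olefin, C8 ester carbon, C10 (CH3-14), C12 lactone C=O, C13 CH2OAc.
- Target ⇐ chloride opening of a C8 (S)-2-methylglycidate ⇐ PMB→Ac exchange ⇐ ring-closing metathesis forming C5=C6 (new step) between the C4 vinyl group and a 5-methylene-2(5H)-furanone; this closes the ten-membered carbocycle and fixes the C1–O–C4 oxolane hemiketal.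
- Methylene butenolide ⇐ 2-methylfuran (singlet oxygen, then dehydration); furan ⇐ Feist–Benary reaction of acetylacetone with 1,3-dichloroacetone (delivers C6, C7, C8, C9, C11, C12, C13).
- C1–C2 ⇐ acylation of a lithiated sulfone (C2–C5, C4 from (S)-2-methylglycidol) by a C1 lactone; C10 ⇐ SN2 of the furyl methyl ketone enolate on ethyl (R)-lactate triflate; C8 ⇐ CBS reduction; side-chain carbinol ⇐ methyl (S)-2-methylglycidate.
- Ring order: furan (step 1) → butenolide (steps 12–13) → ten-membered ring and oxolane (step 15).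

Assumption: 17, 18 and 24 are drawn as open-chain hydroxy ketones although they equilibrate with five-membered hemiketals; 17 is a mixture at the sulfonyl carbon and 22 at its ring hemiketal carbon (both centres are removed later).

**Route**

Step 1
Reactants: 1 pentane-2,4-dione; 2 1,3-dichloropropan-2-one
Product: 4 1-[4-(chloromethyl)-2-methylfuran-3-yl]ethan-1-one, via hydroxydihydrofuran adduct 3 (not isolated)
Conditions: Et3N (1.1 equiv), THF, 0 → 23 °C; then TsOH·H2O (5 mol %), PhMe, 50 °C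
Reagents that add atoms: none
Why: Feist–Benary furan synthesis, in which the diketone carbon adds to the ketone of 2, the enol oxygen displaces one chloride to give 3, and acid-catalysed loss of water aromatises it (no stereocentre).

Step 2
Reactants: 4 1-[4-(chloromethyl)-2-methylfuran-3-yl]ethan-1-one
Product: 5 1-[4-{[(4-methoxyphenyl)methoxy]methyl}-2-methylfuran-3-yl]ethan-1-one
Conditions: 4-methoxybenzyl alcohol (3 equiv), Ag2O (1.0 equiv), CH2Cl2, 23 °C, dark
Reagents that add atoms: 4-methoxybenzyl alcohol, COc1ccc(CO)cc1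
Why: Silver-assisted Williamson-type etherification of the activated furylmethyl chloride under non-basic conditions that leave the methyl ketone untouched.

Step 3
Reactants: 6 ethyl (2R)-2-hydroxypropanoate
Product: 7 ethyl (2R)-2-{[(trifluoromethyl)sulfonyl]oxy}propanoate
Conditions: Tf2O, 2,6-lutidine, CH2Cl2, −78 → 0 °C
Reagents that add atoms: trifluoromethanesulfonic anhydride, O=S(=O)(OS(=O)(=O)C(F)(F)F)C(F)(F)F
Why: O-Sulfonylation of the secondary alcohol, which does not touch the C–O bond and so retains configuration.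

Step 4
Reactants: 5 1-[4-{[(4-methoxyphenyl)methoxy]methyl}-2-methylfuran-3-yl]ethan-1-one; 7 ethyl (2R)-2-{[(trifluoromethyl)sulfonyl]oxy}propanoate
Product: 8 ethyl (2R)-4-[4-{[(4-methoxyphenyl)methoxy]methyl}-2-methylfuran-3-yl]-2-methyl-4-oxobutanoate
Conditions: LiN(iPr)2 (1.05 equiv), THF, −78 °C; then 7 (1.2 equiv), −78 → −30 °C
Reagents that add atoms: none
Why: SN2 alkylation of the kinetic methyl-ketone enolate by the α-triflyloxy ester with clean inversion, which sets C10 as R (the descriptor stays R because the new carbon ranks below the ester carbon).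

Step 5
Reactants: 8 ethyl (2R)-4-[4-{[(4-methoxyphenyl)methoxy]methyl}-2-methylfuran-3-yl]-2-methyl-4-oxobutanoate
Product: 10 (3R,5S)-5-[4-{[(4-methoxyphenyl)methoxy]methyl}-2-methylfuran-3-yl]-3-methyloxolan-2-one, via hydroxy ester 9 (not isolated)
Conditions: (R)-2-methyl-CBS-oxazaborolidine (10 mol %), BH3·SMe2, THF, −20 °C; MeOH; then PPTS (5 mol %), PhMe, 40 °C
Reagents that add atoms: none
Why: Corey–Bakshi–Shibata reduction, in which the (R)-oxazaborolidine delivers hydride to the furyl (large group) ketone to set C8 as S, followed by lactonisation onto the ethyl ester to the trans lactone.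

Step 6
Reactants: 11 [(2S)-2-methyloxiran-2-yl]methanol
Product: 13 (2S)-2-ethenyl-2-methyloxirane, via epoxy aldehyde 12 (not isolated)
Conditions: TEMPO (10 mol %), PhI(OAc)2, CH2Cl2, 0 → 23 °C; aq. NaHCO3 wash; dried solution added to Ph3P=CH2 [from Ph3PCH3Br, KN(SiMe3)2], THF, −78 → 0 °C; distilled as a THF solution
Reagents that add atoms: methyltriphenylphosphonium bromide, C[P+](c1ccccc1)(c1ccccc1)c1ccccc1.[Br-]
Why: TEMPO oxidation then Wittig methylenation; the quaternary epoxide carbon (future C4) cannot epimerise, and the S → R → S labels are descriptor changes only.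

Step 7
Reactants: 13 (2S)-2-ethenyl-2-methyloxirane; 14 (methylsulfonyl)benzene
Product: 16 triethyl{[(3R)-3-methyl-5-(phenylsulfonyl)pent-1-en-3-yl]oxy}silane, via lithium alkoxide 15 (not isolated)
Conditions: n-BuLi (1.0 equiv), THF/DMPU, −78 °C; 13, −78 → 0 °C; then Et3SiCl, DMAP (cat.), 0 → 23 °C
Reagents that add atoms: chlorotriethylsilane, CC[Si](Cl)(CC)CC
Why: SN2 opening of the 2,2-disubstituted epoxide by the sulfonyl carbanion at the unsubstituted CH2 (C3), which leaves the C4 stereocentre untouched, then O-silylation of the tertiary alkoxide.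

Step 8
Reactants: 10 (3R,5S)-5-[4-{[(4-methoxyphenyl)methoxy]methyl}-2-methylfuran-3-yl]-3-methyloxolan-2-one; 16 triethyl{[(3R)-3-methyl-5-(phenylsulfonyl)pent-1-en-3-yl]oxy}silane
Product: 17 (3R,7R,9S)-9-hydroxy-9-[4-{[(4-methoxyphenyl)methoxy]methyl}-2-methylfuran-3-yl]-3,7-dimethyl-5-(phenylsulfonyl)-3-[(triethylsilyl)oxy]non-1-en-6-one
Conditions: 16 (2.1 equiv), n-BuLi (2.1 equiv), THF, −78 °C; then 10, −78 → −40 °C; AcOH quench
Reagents that add atoms: none
Why: Claisen-type acylation of the α-sulfonyl carbanion by the lactone forms C1–C2; the β-keto sulfone is deprotonated at C2 as it forms, which shields C10 from epimerisation.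

Step 9
Reactants: 17 (3R,7R,9S)-9-hydroxy-9-[4-{[(4-methoxyphenyl)methoxy]methyl}-2-methylfuran-3-yl]-3,7-dimethyl-5-(phenylsulfonyl)-3-[(triethylsilyl)oxy]non-1-en-6-one
Product: 18 (3R,7R,9S)-9-hydroxy-9-[4-{[(4-methoxyphenyl)methoxy]methyl}-2-methylfuran-3-yl]-3,7-dimethyl-3-[(triethylsilyl)oxy]non-1-en-6-one
Conditions: SmI2 (2.5 equiv), THF/MeOH, −78 °C
Reagents that add atoms: none
Why: Reductive desulfonylation of an α-sulfonyl ketone by single-electron transfer, which touches no stereocentre.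

Step 10
Reactants: 19 methyl (2S)-2-methyloxirane-2-carboxylate
Product: 20 potassium (2S)-2-methyloxirane-2-carboxylate
Conditions: KOH (1.0 equiv), MeOH, 0 → 23 °C; evaporation
Reagents that add atoms: potassium hydroxide, [K+].[OH-]
Why: Saponification; the quaternary α-carbon cannot epimerise and the salt avoids handling the free epoxy acid.

Step 11
Reactants: 18 (3R,7R,9S)-9-hydroxy-9-[4-{[(4-methoxyphenyl)methoxy]methyl}-2-methylfuran-3-yl]-3,7-dimethyl-3-[(triethylsilyl)oxy]non-1-en-6-one; 20 potassium (2S)-2-methyloxirane-2-carboxylate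
Product: 21 (1S,3R,7R)-1-[4-{[(4-methoxyphenyl)methoxy]methyl}-2-methylfuran-3-yl]-3,7-dimethyl-4-oxo-7-[(triethylsilyl)oxy]non-8-en-1-yl (2S)-2-methyloxirane-2-carboxylate
Conditions: 20, 2,4,6-trichlorobenzoyl chloride, Et3N, THF, 0 °C; then 18, DMAP, PhMe, 23 °C
Reagents that add atoms: none
Why: Yamaguchi esterification of the secondary C8 hydroxyl with retention at C8 and at the acid α-carbon; it must precede furan oxidation so that C8–OH cannot capture the C12 acid.

Step 12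
Reactants: 21 (1S,3R,7R)-1-[4-{[(4-methoxyphenyl)methoxy]methyl}-2-methylfuran-3-yl]-3,7-dimethyl-4-oxo-7-[(triethylsilyl)oxy]non-8-en-1-yl (2S)-2-methyloxirane-2-carboxylate
Product: 22 (1S,3R,7R)-1-[2-hydroxy-4-{[(4-methoxyphenyl)methoxy]methyl}-2-methyl-5-oxo-2,5-dihydrofuran-3-yl]-3,7-dimethyl-4-oxo-7-[(triethylsilyl)oxy]non-8-en-1-yl (2S)-2-methyloxirane-2-carboxylate
Conditions: O2, visible light, 5,10,15,20-tetraphenylporphyrin (1 mol %), iPr2NEt, CH2Cl2, −78 °C
Reagents that add atoms: dioxygen, O=O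
Why: [4+2] addition of singlet oxygen to the furan then Kornblum–DeLaMare fragmentation at the only bridgehead hydrogen (C12–H) gives the 5-hydroxy-5-methylbutenolide regiospecifically (C12=O, C6–OH).

Step 13
Reactants: 22 (1S,3R,7R)-1-[2-hydroxy-4-{[(4-methoxyphenyl)methoxy]methyl}-2-methyl-5-oxo-2,5-dihydrofuran-3-yl]-3,7-dimethyl-4-oxo-7-[(triethylsilyl)oxy]non-8-en-1-yl (2S)-2-methyloxirane-2-carboxylate
Product: 23 (1S,3R,7R)-1-[4-{[(4-methoxyphenyl)methoxy]methyl}-2-methylidene-5-oxo-2,5-dihydrofuran-3-yl]-3,7-dimethyl-4-oxo-7-[(triethylsilyl)oxy]non-8-en-1-yl (2S)-2-methyloxirane-2-carboxylate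
Conditions: MsCl (1.2 equiv), Et3N (3 equiv), CH2Cl2, −40 → 0 °C
Reagents that add atoms: none
Why: Dehydration (enol-lactonisation) of the γ-hydroxybutenolide through its sulfonate/acyloxocarbenium ion with loss of a methyl proton gives the 5-methylene-2(5H)-furanone.

Step 14
Reactants: 23 (1S,3R,7R)-1-[4-{[(4-methoxyphenyl)methoxy]methyl}-2-methylidene-5-oxo-2,5-dihydrofuran-3-yl]-3,7-dimethyl-4-oxo-7-[(triethylsilyl)oxy]non-8-en-1-yl (2S)-2-methyloxirane-2-carboxylate
Product: 24 (1S,3R,7R)-7-hydroxy-1-[4-{[(4-methoxyphenyl)methoxy]methyl}-2-methylidene-5-oxo-2,5-dihydrofuran-3-yl]-3,7-dimethyl-4-oxonon-8-en-1-yl (2S)-2-methyloxirane-2-carboxylate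
Conditions: HF·pyridine, pyridine, THF, 0 → 23 °C
Reagents that add atoms: none
Why: Fluoride cleavage of the tertiary silyl ether frees C4–OH, which then equilibrates with the C1 ketone as the oxolane hemiketal.

Step 15
Reactants: 24 (1S,3R,7R)-7-hydroxy-1-[4-{[(4-methoxyphenyl)methoxy]methyl}-2-methylidene-5-oxo-2,5-dihydrofuran-3-yl]-3,7-dimethyl-4-oxonon-8-en-1-yl (2S)-2-methyloxirane-2-carboxylate
Product: 25 (1S,4R,5E,8S,10R)-1-hydroxy-13-[(4-methoxyphenyl)methoxy]-8-{[(2S)-2-methyloxirane-2-carbonyl]oxy}-1,4-epoxygermacra-5,7(11)-dien-12,6-olide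
Conditions: second-generation Hoveyda–Grubbs catalyst (15 mol %), 1,4-benzoquinone (30 mol %), PhMe (1 mM), 80 °C, Ar sparge
Reagents that add atoms: none
Why: Proposed new method: ring-closing metathesis in which one partner is the exocyclic C=CH2 of a 5-methylene-2(5H)-furanone, an enol-lactone olefin not yet used in metathesis; the ruthenium alkylidene loads on the vinyl group of the tertiary allylic carbinol, adds across the 1,1-disubstituted enol-ester olefin with ruthenium on its CH2 terminus so that cycloreversion gives the trisubstituted C5=C6 bond and Ru=CH2 (no Fischer carbene on the productive path, tetrasubstituted C7=C11 inert), ethene loss drives the reaction, and the oxolane hemiketal (C1 epimers interconvert through the open ketone, only 1S can bridge) templates the ten-membered ring and enforces the ring-cis 5E geometry; the closest known reactions are ring-closing metatheses of acyclic enol ethers and enol esters and of 2-substituted 1,3-dienes.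

Step 16
Reactants: 25 (1S,4R,5E,8S,10R)-1-hydroxy-13-[(4-methoxyphenyl)methoxy]-8-{[(2S)-2-methyloxirane-2-carbonyl]oxy}-1,4-epoxygermacra-5,7(11)-dien-12,6-olide
Product: 26 (1S,4R,5E,8S,10R)-1,13-dihydroxy-8-{[(2S)-2-methyloxirane-2-carbonyl]oxy}-1,4-epoxygermacra-5,7(11)-dien-12,6-olide
Conditions: DDQ (1.5 equiv), CH2Cl2/aq. NaH2PO4–Na2HPO4 (pH 7), 0 → 23 °C
Reagents that add atoms: none
Why: Oxidative cleavage of the 4-methoxybenzyl ether by hydride abstraction; the electron-poor ylidene butenolide, epoxide and hemiketal are inert.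

Step 17
Reactants: 26 (1S,4R,5E,8S,10R)-1,13-dihydroxy-8-{[(2S)-2-methyloxirane-2-carbonyl]oxy}-1,4-epoxygermacra-5,7(11)-dien-12,6-olide
Product: 27 (1S,4R,5E,8S,10R)-13-acetoxy-1-hydroxy-8-{[(2S)-2-methyloxirane-2-carbonyl]oxy}-1,4-epoxygermacra-5,7(11)-dien-12,6-olide
Conditions: Ac2O, pyridine, CH2Cl2, 0 °C
Reagents that add atoms: acetic anhydride, CC(=O)OC(C)=O
Why: Acetylation of the primary allylic alcohol; the tertiary hemiketal hydroxyl does not react under these conditions.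

Step 18
Reactants: 27 (1S,4R,5E,8S,10R)-13-acetoxy-1-hydroxy-8-{[(2S)-2-methyloxirane-2-carbonyl]oxy}-1,4-epoxygermacra-5,7(11)-dien-12,6-olide
Product: 28 (1S,4R,5E,8S,10R)-13-acetoxy-8-{[(2R)-3-chloro-2-hydroxy-2-methylpropanoyl]oxy}-1-hydroxy-1,4-epoxygermacra-5,7(11)-dien-12,6-olide
Conditions: pyridinium chloride (3 equiv), CHCl3, 45 °C
Reagents that add atoms: pyridinium chloride, [Cl-].c1cc[nH+]cc1
Why: Acid-assisted SN2 opening of the glycidic ester by chloride at the CH2 terminus; the quaternary carbinol carbon is untouched (S epoxide becomes R chlorohydrin by priority change only).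

**Compound list**

1 | pentane-2,4-dione | CC(=O)CC(C)=O | starting material
2 | 1,3-dichloropropan-2-one | ClCC(=O)CCl | starting material
3 | 1-[4-(chloromethyl)-4-hydroxy-2-methyl-4,5-dihydrofuran-3-yl]ethan-1-one (racemic) | CC(=O)C1=C(C)OCC1(O)CCl | intermediate
4 | 1-[4-(chloromethyl)-2-methylfuran-3-yl]ethan-1-one | CC(=O)c1c(C)occ1CCl | intermediate
5 | 1-[4-{[(4-methoxyphenyl)methoxy]methyl}-2-methylfuran-3-yl]ethan-1-one | CC(=O)c1c(C)occ1COCc2ccc(OC)cc2 | intermediate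
6 | ethyl (2R)-2-hydroxypropanoate | CCOC(=O)[C@@H](C)O | starting material
7 | ethyl (2R)-2-{[(trifluoromethyl)sulfonyl]oxy}propanoate | CCOC(=O)[C@@H](C)OS(=O)(=O)C(F)(F)F | intermediate
8 | ethyl (2R)-4-[4-{[(4-methoxyphenyl)methoxy]methyl}-2-methylfuran-3-yl]-2-methyl-4-oxobutanoate | CCOC(=O)[C@H](C)CC(=O)c1c(C)occ1COCc2ccc(OC)cc2 | intermediate
9 | ethyl (2R,4S)-4-hydroxy-4-[4-{[(4-methoxyphenyl)methoxy]methyl}-2-methylfuran-3-yl]-2-methylbutanoate | CCOC(=O)[C@H](C)C[C@H](O)c1c(C)occ1COCc2ccc(OC)cc2 | intermediate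
10 | (3R,5S)-5-[4-{[(4-methoxyphenyl)methoxy]methyl}-2-methylfuran-3-yl]-3-methyloxolan-2-one | C[C@@H]1C[C@H](OC1=O)c2c(C)occ2COCc3ccc(OC)cc3 | intermediate
11 | [(2S)-2-methyloxiran-2-yl]methanol | OC[C@]1(C)OC1 | starting material
12 | (2R)-2-methyloxirane-2-carbaldehyde | O=C[C@]1(C)OC1 | intermediate
13 | (2S)-2-ethenyl-2-methyloxirane | C=C[C@]1(C)OC1 | intermediate
14 | (methylsulfonyl)benzene | CS(=O)(=O)c1ccccc1 | starting material
15 | lithium (3R)-3-methyl-5-(phenylsulfonyl)pent-1-en-3-olate | [Li+].C=C[C@](C)([O-])CCS(=O)(=O)c1ccccc1 | intermediate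
16 | triethyl{[(3R)-3-methyl-5-(phenylsulfonyl)pent-1-en-3-yl]oxy}silane | C=C[C@](C)(O[Si](CC)(CC)CC)CCS(=O)(=O)c1ccccc1 | intermediate
17 | (3R,7R,9S)-9-hydroxy-9-[4-{[(4-methoxyphenyl)methoxy]methyl}-2-methylfuran-3-yl]-3,7-dimethyl-5-(phenylsulfonyl)-3-[(triethylsilyl)oxy]non-1-en-6-one (C5 epimers) | C=C[C@](C)(O[Si](CC)(CC)CC)CC(S(=O)(=O)c1ccccc1)C(=O)[C@H](C)C[C@H](O)c2c(C)occ2COCc3ccc(OC)cc3 | intermediate
18 | (3R,7R,9S)-9-hydroxy-9-[4-{[(4-methoxyphenyl)methoxy]methyl}-2-methylfuran-3-yl]-3,7-dimethyl-3-[(triethylsilyl)oxy]non-1-en-6-one | C=C[C@](C)(O[Si](CC)(CC)CC)CCC(=O)[C@H](C)C[C@H](O)c1c(C)occ1COCc2ccc(OC)cc2 | intermediate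
19 | methyl (2S)-2-methyloxirane-2-carboxylate | COC(=O)[C@@]1(C)OC1 | starting material
20 | potassium (2S)-2-methyloxirane-2-carboxylate | [K+].[O-]C(=O)[C@@]1(C)OC1 | intermediate
21 | (1S,3R,7R)-1-[4-{[(4-methoxyphenyl)methoxy]methyl}-2-methylfuran-3-yl]-3,7-dimethyl-4-oxo-7-[(triethylsilyl)oxy]non-8-en-1-yl (2S)-2-methyloxirane-2-carboxylate | C=C[C@](C)(O[Si](CC)(CC)CC)CCC(=O)[C@H](C)C[C@H](OC(=O)[C@@]1(C)OC1)c2c(C)occ2COCc3ccc(OC)cc3 | intermediate
22 | (1S,3R,7R)-1-[2-hydroxy-4-{[(4-methoxyphenyl)methoxy]methyl}-2-methyl-5-oxo-2,5-dihydrofuran-3-yl]-3,7-dimethyl-4-oxo-7-[(triethylsilyl)oxy]non-8-en-1-yl (2S)-2-methyloxirane-2-carboxylate (epimers at the ring hemiketal carbon) | C=C[C@](C)(O[Si](CC)(CC)CC)CCC(=O)[C@H](C)C[C@H](OC(=O)[C@@]1(C)OC1)C2=C(COCc3ccc(OC)cc3)C(=O)OC2(C)O | intermediate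
23 | (1S,3R,7R)-1-[4-{[(4-methoxyphenyl)methoxy]methyl}-2-methylidene-5-oxo-2,5-dihydrofuran-3-yl]-3,7-dimethyl-4-oxo-7-[(triethylsilyl)oxy]non-8-en-1-yl (2S)-2-methyloxirane-2-carboxylate | C=C[C@](C)(O[Si](CC)(CC)CC)CCC(=O)[C@H](C)C[C@H](OC(=O)[C@@]1(C)OC1)C2=C(COCc3ccc(OC)cc3)C(=O)OC2=C | intermediate
24 | (1S,3R,7R)-7-hydroxy-1-[4-{[(4-methoxyphenyl)methoxy]methyl}-2-methylidene-5-oxo-2,5-dihydrofuran-3-yl]-3,7-dimethyl-4-oxonon-8-en-1-yl (2S)-2-methyloxirane-2-carboxylate | C=C[C@](C)(O)CCC(=O)[C@H](C)C[C@H](OC(=O)[C@@]1(C)OC1)C2=C(COCc3ccc(OC)cc3)C(=O)OC2=C | intermediate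
25 | (1S,4R,5E,8S,10R)-1-hydroxy-13-[(4-methoxyphenyl)methoxy]-8-{[(2S)-2-methyloxirane-2-carbonyl]oxy}-1,4-epoxygermacra-5,7(11)-dien-12,6-olide | COc1ccc(COCC2=C3/C(=C\[C@@]4(C)CC[C@](O)(O4)[C@H](C)C[C@@H]3OC(=O)[C@@]5(C)OC5)OC2=O)cc1 | intermediate
26 | (1S,4R,5E,8S,10R)-1,13-dihydroxy-8-{[(2S)-2-methyloxirane-2-carbonyl]oxy}-1,4-epoxygermacra-5,7(11)-dien-12,6-olide | OCC1=C2/C(=C\[C@@]3(C)CC[C@](O)(O3)[C@H](C)C[C@@H]2OC(=O)[C@@]4(C)OC4)OC1=O | intermediate
27 | (1S,4R,5E,8S,10R)-13-acetoxy-1-hydroxy-8-{[(2S)-2-methyloxirane-2-carbonyl]oxy}-1,4-epoxygermacra-5,7(11)-dien-12,6-olide | CC(=O)OCC1=C2/C(=C\[C@@]3(C)CC[C@](O)(O3)[C@H](C)C[C@@H]2OC(=O)[C@@]4(C)OC4)OC1=O | intermediate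
28 | (1S,4R,5E,8S,10R)-13-acetoxy-8-{[(2R)-3-chloro-2-hydroxy-2-methylpropanoyl]oxy}-1-hydroxy-1,4-epoxygermacra-5,7(11)-dien-12,6-olide (CNP0414417.3) | CC(=O)OCC1=C2/C(=C\[C@@]3(C)CC[C@](O)(O3)[C@H](C)C[C@@H]2OC(=O)[C@@](C)(O)CCl)OC1=O | target

**Step count and risks**

Total steps: 18. Longest linear sequence: 14 (steps 1, 2, 4, 5, 8, 9, 11–18).

Step 15 (the new ring-closing metathesis) is the most likely to fail: both olefins are hindered and the enol-lactone olefin is untested in metathesis. The fallback uses known chemistry, sets out from 2 and comes back at 25. It closes the ring by an intramolecular Horner–Wadsworth–Emmons olefination of a 5-phosphono-2(5H)-furanone with a C5 aldehyde, the established carbonyl route to γ-alkylidene butenolides. That route cannot excise the extra methyl carbon, so it needs a furan without the 2-methyl group. Feist–Benary reaction of 2 with the sodium salt of formylacetone (NaOCH=CHC(O)CH3) gives the des-methyl furyl ketone F1. The operations of steps 2, 4 and 5 then give the PMB ether F2, the keto ester F3 and the trans lactone F4. Acylation of lithiated 16, SmI2 and Yamaguchi esterification with 20 (as in steps 8, 9, 11) give the keto sulfone F5, the hydroxy ketone F6 and the furyl glycidate F7. Photooxygenation with iPr2NEt, which removes the less hindered bridgehead hydrogen next to the CH2OPMB group, gives the γ-hydroxybutenolide F8. Dimethyl phosphite (Et3N cat., then PPTS) gives the butenolide phosphonate F9. HF·pyridine gives the tertiary alcohol F10. OsO4/NaIO4 cleaves the vinyl group to the aldehyde F11. LiCl/iPr2NEt in MeCN at high dilution closes the ring to 25, with the ring enforcing the same olefin geometry.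

Step 7 may give SN2′ attack of the sulfonyl carbanion on the vinyl epoxide instead of attack at the epoxide CH2. The fallback sets out from 11 and comes back at 16, and installs the vinyl group after the opening. NaH/4-methoxybenzyl chloride converts 11 into the glycidyl PMB ether F12. Lithiated 14 opens it at CH2 (no allylic pathway) and Et3SiCl traps the alkoxide as the silyl ether sulfone F13. DDQ frees the primary alcohol F14. Dess–Martin periodinane gives the aldehyde F15, and Ph3P=CH2 gives 16.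

Step 4 may suffer E2 elimination of the secondary triflate or O-alkylation of the hindered enolate. The fallback sets out from 5 and comes back at 10, and sets C8 before C10. The enolate of 5 [LiN(iPr)2] is alkylated with ethyl bromoacetate to the unbranched keto ester F16. CBS reduction and lactonisation as in step 5 give the (S)-lactone F17. LiN(iPr)2 then MeI methylates the lactone enolate anti to the furyl group to give the trans lactone 10.

**Further compounds**

F1 | step 15 | 1-[4-(chloromethyl)furan-3-yl]ethan-1-one | CC(=O)c1cocc1CCl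
F2 | step 15 | 1-(4-{[(4-methoxyphenyl)methoxy]methyl}furan-3-yl)ethan-1-one | CC(=O)c1cocc1COCc2ccc(OC)cc2
F3 | step 15 | ethyl (2R)-4-(4-{[(4-methoxyphenyl)methoxy]methyl}furan-3-yl)-2-methyl-4-oxobutanoate | CCOC(=O)[C@H](C)CC(=O)c1cocc1COCc2ccc(OC)cc2
F4 | step 15 | (3R,5S)-5-(4-{[(4-methoxyphenyl)methoxy]methyl}furan-3-yl)-3-methyloxolan-2-one | C[C@@H]1C[C@H](OC1=O)c2cocc2COCc3ccc(OC)cc3
F5 | step 15 | (3R,7R,9S)-9-hydroxy-9-(4-{[(4-methoxyphenyl)methoxy]methyl}furan-3-yl)-3,7-dimethyl-5-(phenylsulfonyl)-3-[(triethylsilyl)oxy]non-1-en-6-one | C=C[C@](C)(O[Si](CC)(CC)CC)CC(S(=O)(=O)c1ccccc1)C(=O)[C@H](C)C[C@H](O)c2cocc2COCc3ccc(OC)cc3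
F6 | step 15 | (3R,7R,9S)-9-hydroxy-9-(4-{[(4-methoxyphenyl)methoxy]methyl}furan-3-yl)-3,7-dimethyl-3-[(triethylsilyl)oxy]non-1-en-6-one | C=C[C@](C)(O[Si](CC)(CC)CC)CCC(=O)[C@H](C)C[C@H](O)c1cocc1COCc2ccc(OC)cc2
F7 | step 15 | (1S,3R,7R)-1-(4-{[(4-methoxyphenyl)methoxy]methyl}furan-3-yl)-3,7-dimethyl-4-oxo-7-[(triethylsilyl)oxy]non-8-en-1-yl (2S)-2-methyloxirane-2-carboxylate | C=C[C@](C)(O[Si](CC)(CC)CC)CCC(=O)[C@H](C)C[C@H](OC(=O)[C@@]1(C)OC1)c2cocc2COCc3ccc(OC)cc3
F8 | step 15 | (1S,3R,7R)-1-(2-hydroxy-4-{[(4-methoxyphenyl)methoxy]methyl}-5-oxo-2,5-dihydrofuran-3-yl)-3,7-dimethyl-4-oxo-7-[(triethylsilyl)oxy]non-8-en-1-yl (2S)-2-methyloxirane-2-carboxylate | C=C[C@](C)(O[Si](CC)(CC)CC)CCC(=O)[C@H](C)C[C@H](OC(=O)[C@@]1(C)OC1)C2=C(COCc3ccc(OC)cc3)C(=O)OC2O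
F9 | step 15 | (1S,3R,7R)-1-[2-(dimethoxyphosphoryl)-4-{[(4-methoxyphenyl)methoxy]methyl}-5-oxo-2,5-dihydrofuran-3-yl]-3,7-dimethyl-4-oxo-7-[(triethylsilyl)oxy]non-8-en-1-yl (2S)-2-methyloxirane-2-carboxylate | C=C[C@](C)(O[Si](CC)(CC)CC)CCC(=O)[C@H](C)C[C@H](OC(=O)[C@@]1(C)OC1)C2=C(COCc3ccc(OC)cc3)C(=O)OC2P(=O)(OC)OC
F10 | step 15 | (1S,3R,7R)-1-[2-(dimethoxyphosphoryl)-4-{[(4-methoxyphenyl)methoxy]methyl}-5-oxo-2,5-dihydrofuran-3-yl]-7-hydroxy-3,7-dimethyl-4-oxonon-8-en-1-yl (2S)-2-methyloxirane-2-carboxylate | C=C[C@](C)(O)CCC(=O)[C@H](C)C[C@H](OC(=O)[C@@]1(C)OC1)C2=C(COCc3ccc(OC)cc3)C(=O)OC2P(=O)(OC)OC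
F11 | step 15 | (1S,3R,7R)-1-[2-(dimethoxyphosphoryl)-4-{[(4-methoxyphenyl)methoxy]methyl}-5-oxo-2,5-dihydrofuran-3-yl]-7-hydroxy-3,7-dimethyl-4,8-dioxooctyl (2S)-2-methyloxirane-2-carboxylate | O=C[C@](C)(O)CCC(=O)[C@H](C)C[C@H](OC(=O)[C@@]1(C)OC1)C2=C(COCc3ccc(OC)cc3)C(=O)OC2P(=O)(OC)OC
F12 | step 7 | (2R)-2-{[(4-methoxyphenyl)methoxy]methyl}-2-methyloxirane | COc1ccc(COC[C@]2(C)OC2)cc1
F13 | step 7 | triethyl{[(2R)-1-[(4-methoxyphenyl)methoxy]-2-methyl-4-(phenylsulfonyl)butan-2-yl]oxy}silane | COc1ccc(COC[C@](C)(O[Si](CC)(CC)CC)CCS(=O)(=O)c2ccccc2)cc1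
F14 | step 7 | (2R)-2-methyl-4-(phenylsulfonyl)-2-[(triethylsilyl)oxy]butan-1-ol | OC[C@](C)(O[Si](CC)(CC)CC)CCS(=O)(=O)c1ccccc1
F15 | step 7 | (2R)-2-methyl-4-(phenylsulfonyl)-2-[(triethylsilyl)oxy]butanal | O=C[C@](C)(O[Si](CC)(CC)CC)CCS(=O)(=O)c1ccccc1
F16 | step 4 | ethyl 4-[4-{[(4-methoxyphenyl)methoxy]methyl}-2-methylfuran-3-yl]-4-oxobutanoate | CCOC(=O)CCC(=O)c1c(C)occ1COCc2ccc(OC)cc2
F17 | step 4 | (5S)-5-[4-{[(4-methoxyphenyl)methoxy]methyl}-2-methylfuran-3-yl]oxolan-2-one | O=C1CC[C@H](O1)c2c(C)occ2COCc3ccc(OC)cc3
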